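(Readings and results were generated by integration from invented constants; noise was put on by code.)

in all of them: left-handed substrate 16 mM; right-handed substrate 16 mM; precatalyst 3.2 mM

| flask | coupling partner | free catalyst | remark | time |
|---|---|---|---|---|
| grey | 32 mM | 4.5 mM | run made earlier |  |
| ochre | 32 mM | 7 mM | run made earlier |  |
| teal | 16 mM | 3.2 mM | run made earlier |  |
| flask | 32.0 mM | 3.2 mM |  | 2.5 d |

| run | time / h | left-handed product / % | right-handed product / % |
|---|---|---|---|
| grey | 3.00 | 33.8 | 5.6 |
| grey | 10.0 | 47.1 | 10.9 |
| grey | 15.0 | 49.6 | 12.7 |
| grey | 25.0 | 54.1 | 14.9 |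
| grey | 40.0 | 56.2 | 15.0 |
| ochre | 8.00 | 47.6 | 12.6 |
| ochre | 15.0 | 51.9 | 16.6 |
| ochre | 20.0 | 53.8 | 16.8 |
| ochre | 30.0 | 56.5 | 18.9 |
| ochre | 40.0 | 58.2 | 18.5 |
| teal | 3.00 | 16.1 | 1.5 |
| teal | 5.00 | 21.9 | 3.5 |
| teal | 10.0 | 28.4 | 3.5 |
| teal | 20.0 | 33.7 | 4.5 |
| teal | 40.0 | 35.6 | 4.7 |

(each reading ± 0.5 percentage points)

- free catalyst is single-handed; left-handed substrate and right-handed substrate are mirror images of each other, charged as a racemate, each of them at the stated concentration
- the analysis behind the earlier runs scatters by 0.5 percentage points, standard deviation
- an excess is the difference of the two amounts in percent of their sum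
- an excess is below zero if the other one leads

* excess of left-handed product over right-handed product in the product at 3.0 h
* excess of left-handed product over right-handed product in the product at 2.5 d
* part of the left-handed substrate and right-handed substrate charged together that has reacted at 2.5 d

1. I decided to reckon this flask by its coupling partner, not its substrates, taking each product formed to spend one coupling partner.

2. Slope at the start: the teal run had formed 17.6 % of product at 3.00 h, with the flask's free catalyst but 16 mM of coupling partner. The flask's c(coupling partner) is twice that, and I scaled the slope with it, which gave about 35.2 % at 3.0 h.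

3. Knee: the grey run's left-handed product reached 49.6 %, about half of the charge and so the amount of left-handed substrate charged, at 15.0 h. It then crept to 56.2 %, so the substrates interconverted. Stretching the time by the ratio of free catalyst put the flask's knee near 21.1 h.

4. Level: product per coupling partner charged, as read at 40.0 h, was 71.2 % in the grey run and 76.7 % in the ochre run. A straight line to 3.2 mM of free catalyst gave 68.3 % for this partner yield, the product formed per coupling partner charged. The time of the last grey reading, stretched the same way, falls at 56.3 h, earlier than 60 h, so I expected the flask to stand at 68.3 % reacted.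

5. The forecast gave an excess of left-handed product of 75 % (69 % to 81 %) at 3.0 h and 60 % (55 % to 66 %) at 2.5 d, and 69.5 % (63 % to 74 %) reacted at 2.5 d, on this ground: “Conversion plateaus early, so the catalyst is dying”.

6. The flask gave those three, in the same order, as 75.8 %, 63.2 % and 69.8 %.

    precatalyst → racemization catalyst (k = 4.10 × 10⁻⁶ s⁻¹)
    coupling partner + free catalyst + right-handed substrate → free catalyst + right-handed product (k = 0.0970 L² mol⁻² s⁻¹)
    left-handed substrate + racemization catalyst ⇌ right-handed substrate + racemization catalyst, rate k3*[racemization catalyst]*[left-handed substrate] forward; the back reaction follows from the equilibrium constant (k = 0.00960 L mol⁻¹ s⁻¹)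
    coupling partner + free catalyst + left-handed substrate → free catalyst + left-handed product (k = 1.00 L² mol⁻² s⁻¹)
    coupling partner → decomposed reagent (k = 8.90 × 10⁻⁶ s⁻¹)

At the end of the flask, free catalyst stood at 100 %, while coupling partner, the limiting reagent, was down to 0.51 % of its charge, less than the 31 % of right-handed substrate left. Its partner yield was 69.8 %, against my 68.3 %. For the neighbour charged with 13 mM of coupling partner, I drew the line from 68.3 % through the teal run's 80.6 %, read at 40.0 h. That gave a partner yield of 82.9 %, and so 33.7 % reacted. That neighbour gave 33.2 %.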